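The route rests on cutting ring B between C8 and C9. Both atoms are α-carbons of carbonyl groups (C8 to the C12 ester, C9 to the C11 aldehyde carbon), so the bond joins two centres of like polarity and is made oxidatively from a tethered dianion. In one anodic operation an ester enolate on the C10 arm and a dienolate on the C5 arm of a fully substituted ring A couple, closing ring B as a trans-decalin and setting C9. The precursor is a cyclohexane with 1α-OTBS, 3β-Cl, the quaternary C4 and C10, a tert-butyl acetate arm on C10 and an (E)-methyl but-2-enoate arm on C5.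

Key step: step 17

Remark: ring positions follow the numbering of the target decalin (C1 to C10, C11 on C9, C12 on C8; β is the face of the C10 methyl group; NAP = naphthalen-2-ylmethyl), and it is assumed that one of the two pseudoenantiomeric cinchona-derived primary amines gives the (3R)-adduct 6 in step 3.

Step 1
Reactants: 1 but-3-en-1-ol
Product: 2 2-[(but-3-en-1-yloxy)methyl]naphthalene
Conditions: NaH, Bu4NI (cat.), THF, 0 °C to rt
Reagents that add atoms: 2-(bromomethyl)naphthalene, BrCc1ccc2ccccc2c1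
Why: Williamson ether synthesis installs a NAP ether that tolerates strong base, oxalyl chloride and hydride and is later removed oxidatively without touching silyl ethers.

Step 2
Reactants: 2 2-[(but-3-en-1-yloxy)methyl]naphthalene; 3 but-3-en-2-one
Product: 4 (3E)-6-(naphthalen-2-ylmethoxy)hex-3-en-2-one
Conditions: second-generation Hoveyda–Grubbs catalyst [RuCl2(H2IMes)(=CH-C6H4-2-OiPr)] (2 mol %), 3 (3 equiv), CH2Cl2, 40 °C
Reagents that add atoms: none
Why: Olefin cross-metathesis of a terminal alkene with an electron-poor vinyl ketone favours the cross product and gives the more stable E-enone.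

Step 3
Reactants: 4 (3E)-6-(naphthalen-2-ylmethoxy)hex-3-en-2-one; 5 diethyl propanedioate
Product: 6 diethyl 2-[(3R)-1-(naphthalen-2-ylmethoxy)-5-oxohexan-3-yl]propanedioate
Conditions: 9-amino-9-deoxy-epi-cinchona primary amine (20 mol %, the pseudoenantiomer that gives 3R), PhCO2H (40 mol %), toluene, rt
Reagents that add atoms: none
Why: Organocatalytic Michael addition through a chiral iminium ion, in which the amine shields one face of the enone and so sets the stereocentre that becomes C5.

Step 4
Reactants: 6 diethyl 2-[(3R)-1-(naphthalen-2-ylmethoxy)-5-oxohexan-3-yl]propanedioate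
Product: 7 ethyl (1S,6R)-6-[2-(naphthalen-2-ylmethoxy)ethyl]-2,4-dioxocyclohexane-1-carboxylate
Conditions: NaOEt (1.2 equiv), EtOH, 0 °C to 50 °C; acidic work-up (1 M HCl)
Reagents that add atoms: none
Why: Intramolecular Claisen (Dieckmann-type) condensation of the methyl ketone enolate onto one malonate ester closes the six-membered ring and is driven by formation of the diketonate, while the non-enolisable C5 centre is kept and the ester-bearing carbon settles trans to it.

Step 5
Reactants: 7 ethyl (1S,6R)-6-[2-(naphthalen-2-ylmethoxy)ethyl]-2,4-dioxocyclohexane-1-carboxylate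
Product: 8 ethyl (1S,6R)-4-ethoxy-6-[2-(naphthalen-2-ylmethoxy)ethyl]-2-oxocyclohex-3-ene-1-carboxylate
Conditions: EtOH, TsOH·H2O (5 mol %), benzene, reflux, Dean–Stark trap
Reagents that add atoms: ethanol, CCO
Why: Acid-catalysed enol etherification of the 1,3-dione should occur at the unhindered carbonyl remote from the ester-bearing carbon, leaving the other carbonyl as a hydrogen-bonded β-keto ester, so the future C1 and C3 are told apart.

Step 6
Reactants: 8 ethyl (1S,6R)-4-ethoxy-6-[2-(naphthalen-2-ylmethoxy)ethyl]-2-oxocyclohex-3-ene-1-carboxylate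
Product: 9 (5R)-3-ethoxy-5-[2-(naphthalen-2-ylmethoxy)ethyl]cyclohex-2-en-1-one
Conditions: NaCl, H2O (3 equiv), DMSO, 140 °C
Reagents that add atoms: none
Why: Krapcho dealkoxycarbonylation removes the ester that served as regiochemical marker, and the fixed enol ether keeps 9 a single enantiomer under these neutral conditions.

Step 7
Reactants: 9 (5R)-3-ethoxy-5-[2-(naphthalen-2-ylmethoxy)ethyl]cyclohex-2-en-1-one
Product: 11 (5R,6S)-3-ethoxy-6-methyl-5-[2-(naphthalen-2-ylmethoxy)ethyl]cyclohex-2-en-1-one, via lithium enolate 10 (not isolated)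
Conditions: LiN(iPr)2 (1.05 equiv), THF, −78 °C; then MeI, −78 °C to 0 °C
Reagents that add atoms: iodomethane, CI
Why: Stork–Danheiser α′-alkylation of the vinylogous ester through its kinetic cross-conjugated enolate, the configuration at the new methyl-bearing carbon being irrelevant because it is enolised again in step 8.

Step 8
Reactants: 11 (5R,6S)-3-ethoxy-6-methyl-5-[2-(naphthalen-2-ylmethoxy)ethyl]cyclohex-2-en-1-one; 12 5-iodo-2-methylpent-2-ene
Product: 14 (5R,6S)-3-ethoxy-6-methyl-6-(4-methylpent-3-en-1-yl)-5-[2-(naphthalen-2-ylmethoxy)ethyl]cyclohex-2-en-1-one, via lithium enolate 13 (not isolated)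
Conditions: LiN(iPr)2 (1.2 equiv), THF, −78 °C; then DMPU, 12 (3 equiv), −78 °C to rt
Reagents that add atoms: none
Why: Second Stork–Danheiser alkylation, in which the C5 side chain sits pseudoaxial to avoid allylic strain with the enolate methyl and the iodide enters from the opposite face, placing the 4-methylpent-3-enyl group trans to the C5 arm (4α) and the methyl cis (4β).

Step 9
Reactants: 14 (5R,6S)-3-ethoxy-6-methyl-6-(4-methylpent-3-en-1-yl)-5-[2-(naphthalen-2-ylmethoxy)ethyl]cyclohex-2-en-1-one
Product: 15 (4S,5R)-3-chloro-4-methyl-4-(4-methylpent-3-en-1-yl)-5-[2-(naphthalen-2-ylmethoxy)ethyl]cyclohex-2-en-1-one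
Conditions: (COCl)2 (1.5 equiv), DMF (cat.), CH2Cl2, 0 °C to rt
Reagents that add atoms: oxalyl chloride, O=C(Cl)C(Cl)=O
Why: Deoxychlorination of a vinylogous ester with 1,3-transposition: the carbonyl oxygen is acylated, chloride adds to the activated former carbonyl carbon (C3) and chloride then dealkylates the ethyl oxocarbenium ion, so the ketone reappears at C1 and chlorine sits on C3 next to the quaternary C4.

Step 10
Reactants: 15 (4S,5R)-3-chloro-4-methyl-4-(4-methylpent-3-en-1-yl)-5-[2-(naphthalen-2-ylmethoxy)ethyl]cyclohex-2-en-1-one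
Product: 17 (4S,5R,6R)-3-chloro-4,6-dimethyl-4-(4-methylpent-3-en-1-yl)-5-[2-(naphthalen-2-ylmethoxy)ethyl]cyclohex-2-en-1-one, via lithium enolate 16 (not isolated)
Conditions: LiN(iPr)2 (1.05 equiv), THF, −78 °C; then MeI, −78 °C to −20 °C
Reagents that add atoms: iodomethane, CI
Why: Kinetic α′-enolate alkylation, regiospecific because C4 is quaternary and only C10 carries protons, with the C10 configuration again irrelevant at this stage.

Step 11
Reactants: 17 (4S,5R,6R)-3-chloro-4,6-dimethyl-4-(4-methylpent-3-en-1-yl)-5-[2-(naphthalen-2-ylmethoxy)ethyl]cyclohex-2-en-1-one; 18 tert-butyl bromoacetate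
Product: 20 tert-butyl 2-[(1R,5S,6R)-4-chloro-1,5-dimethyl-5-(4-methylpent-3-en-1-yl)-6-[2-(naphthalen-2-ylmethoxy)ethyl]-2-oxocyclohex-3-en-1-yl]acetate, via lithium enolate 19 (not isolated)
Conditions: LiN(iPr)2 (1.15 equiv), THF, −78 °C; then DMPU, 18 (1.5 equiv), −78 °C to −20 °C
Reagents that add atoms: none
Why: Enolate alkylation with a reactive α-bromo ester builds the C10 quaternary centre, the electrophile approaching anti to the neighbouring C5 arm so that the acetate arm becomes 10α (trans to the C5 arm) and the methyl 10β.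

Step 12
Reactants: 20 tert-butyl 2-[(1R,5S,6R)-4-chloro-1,5-dimethyl-5-(4-methylpent-3-en-1-yl)-6-[2-(naphthalen-2-ylmethoxy)ethyl]-2-oxocyclohex-3-en-1-yl]acetate
Product: 21 ring A allylic alcohol (20 with the C1 ketone reduced to the 1α-alcohol, OH cis to the CH2CO2tBu arm)
Conditions: (R)-2-methyl-CBS-oxazaborolidine (0.5 equiv), catecholborane (2 equiv), toluene, −78 °C
Reagents that add atoms: none
Why: Corey–Bakshi–Shibata reduction, in which the ketone binds the oxazaborolidine anti to its bulkier flank (quaternary C10) and the (R)-catalyst delivers hydride to the β-face, giving the 1α-alcohol under reagent control while catecholborane spares the side-chain alkene and the ester.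

Step 13
Reactants: 21 ring A allylic alcohol (1α-OH, C2=C3–Cl)
Product: 22 ring A chloro alcohol (1α-OH, 3β-Cl, ring saturated)
Conditions: [Rh(nbd)(dppb)]BF4 (10 mol %), H2 (50 bar), CH2Cl2, rt
Reagents that add atoms: none
Why: Hydroxyl-directed homogeneous hydrogenation: the cationic rhodium catalyst is held by the 1α-hydroxyl and adds H2 to the α-face of the C2=C3 chloroalkene, so chlorine ends up 3β (trans to the hydroxyl), while the undirected trisubstituted side-chain alkene is expected to stay untouched by this catalyst.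

Step 14
Reactants: 22 ring A chloro alcohol (1α-OH, 3β-Cl)
Product: 23 TBS ether of 22 (1α-OTBS)
Conditions: TBSOTf (1.5 equiv), 2,6-lutidine (3 equiv), CH2Cl2, −78 °C to 0 °C
Reagents that add atoms: tert-butyldimethylsilyl trifluoromethanesulfonate, CC(C)(C)[Si](C)(C)OS(=O)(=O)C(F)(F)F
Why: Silylation of a hindered secondary alcohol with a silyl triflate and a hindered base, which also ends the risk of lactonisation onto the neighbouring tert-butyl ester.

Step 15
Reactants: 23 TBS ether (1α-OTBS, 5β-CH2CH2ONAP)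
Product: 24 primary alcohol (5β-CH2CH2OH)
Conditions: DDQ (1.5 equiv), CH2Cl2/pH 7 phosphate buffer (10:1), 0 °C to rt
Reagents that add atoms: none
Why: Oxidative cleavage of the NAP ether by DDQ (hydride abstraction at the naphthylmethyl carbon, then hydrolysis) leaves the silyl ether, tert-butyl ester, chloride and alkene intact.

Step 16
Reactants: 24 primary alcohol (5β-CH2CH2OH); 25 methyl (triphenylphosphoranylidene)acetate
Product: 27 coupling precursor (ring A diester with 10α-CH2CO2tBu and 5β-(E)-CH2CH=CHCO2Me), via aldehyde 26 (not isolated)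
Conditions: Dess–Martin periodinane (1.3 equiv), CH2Cl2, 0 °C to rt; then 25 (2.5 equiv), rt
Reagents that add atoms: none
Why: Dess–Martin oxidation followed in the same flask by Wittig olefination with a stabilised ylide, which gives the E-enoate.

Step 17
Reactants: 27 coupling precursor
Product: 29 trans-decalin 6-ene 8,9-diester (8α-CO2Me; 9β-CO2tBu), via dilithium dianion 28 (not isolated)
Conditions: 27 added to LiN(iPr)2 (2.2 equiv), DMPU (4 equiv), THF, −78 °C; then constant-current electrolysis (2.1 F/mol), reticulated vitreous carbon anode, divided cell (Pt cathode, catholyte THF/LiClO4/AcOH), 0.2 M LiClO4, THF, −78 °C, 0.01 M in substrate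
Reagents that add atoms: none
Why: Proposed new method: double deprotonation gives a dianion whose C5 arm is a 6Z-dienolate (γ-deprotonation of an E-enoate gives the Z-dienolate) and whose C10 arm is a tert-butyl ester enolate; the anode removes one electron from the more easily oxidised dienolate, the delocalised radical attacks the neighbouring enolate carbon C9 through its α-carbon C8, and loss of a second electron from the resulting ester radical anion gives the neutral succinate. The closest known reactions are the oxidative heterocoupling of two different lithium enolates with Fe(acac)3 or Cu(2-ethylhexanoate)2 and the anodic dimerisation of ester enolates, whereas an intramolecular anodic cross-coupling of a dienolate with an ester enolate has not been described. Ring B closes in a 6-exo-trig mode onto the C9=C11 enolate, since attack through the γ-carbon C6 would give a cyclobutane. C9 is set by the chair-like transition state on the trans-diequatorial C5/C10 arms, in which the bulky tert-butyl ketene acetal unit points outward (equatorial, β); C8 is formed trans to it and is erased in step 18, where C9 can also still equilibrate. The step needs cross- over homo-coupling and α- over γ-attack: the tether and high dilution secure the first and ring size the second, while adding 27 to excess base keeps any mono-enolate short-lived so that the ester enolate does not add to C7 of an intact enoate.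

Step 18
Reactants: 29 trans-decalin 6-ene 8,9-diester
Product: 30 trans-decalin 7-ene-8-methyl ester with 9β-CO2tBu
Conditions: DBU (3 equiv), toluene, 80 °C
Reagents that add atoms: none
Why: Base-mediated isomerisation of a β,γ-unsaturated ester into conjugation (deprotonation at C8, reprotonation at C6) gives the 7-ene-8-ester, and under these equilibrating conditions the C9 ester should end up equatorial (β).

Step 19
Reactants: 30 trans-decalin 7-ene-8-methyl ester
Product: 31 side-chain (R)-epoxide of 30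
Conditions: D-fructose-derived Shi ketone (1,2:4,5-di-O-isopropylidene-β-D-erythro-2,3-hexodiulo-2,6-pyranose, 0.3 equiv), Oxone (2KHSO5·KHSO4·K2SO4), K2CO3, Bu4NHSO4, MeCN/dimethoxymethane/aqueous Na2B4O7 buffer (pH 10.5), 0 °C
Reagents that add atoms: potassium peroxymonosulfate (Oxone), [K+].[O-]S(=O)(=O)OO
Why: Shi epoxidation, in which the chiral dioxirane attacks only the electron-rich trisubstituted side-chain alkene (the enoate is inert) and should give the (R)-epoxide under reagent control through its spiro transition state.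

Step 20
Reactants: 31 side-chain (R)-epoxide
Product: 32 allylic TBS ether (side chain CH2CH2CH(OTBS)C(CH3)=CH2, R)
Conditions: TBSOTf (1.5 equiv), DBU (2 equiv), toluene, −78 °C to rt
Reagents that add atoms: tert-butyldimethylsilyl trifluoromethanesulfonate, CC(C)(C)[Si](C)(C)OS(=O)(=O)C(F)(F)F
Why: Silyl triflate/amidine isomerisation of an epoxide to an allylic silyl ether, in which O-silylation opens the ring at the tertiary carbon and DBU removes a methyl proton, so the isopropenyl carbinol is formed with the C–O stereocentre untouched.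

Step 21
Reactants: 32 allylic TBS ether (9β-CO2tBu)
Product: 34 C11 carboxylic acid (9β-CO2H), via trimethylsilyl ester 33 (not isolated)
Conditions: TMSOTf (2 equiv), 2,6-lutidine (3 equiv), CH2Cl2, 0 °C; then aqueous NaH2PO4
Reagents that add atoms: none
Why: Silyl triflate-mediated cleavage of a tert-butyl ester (O-silylation, loss of isobutene, hydrolysis of the silyl ester) spares the TBS ethers, the methyl ester and the alkenes.

Step 22
Reactants: 34 C11 carboxylic acid
Product: 36 bis-TBS aldehyde (9β-CHO), via acid chloride 35 (not isolated)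
Conditions: 1-chloro-N,N,2-trimethylprop-1-en-1-amine (1.2 equiv), CH2Cl2, 0 °C to rt; then LiAlH(OtBu)3 (1.2 equiv), THF, −78 °C
Reagents that add atoms: none
Why: Neutral acid chloride formation with an α-chloroenamine and partial reduction with LiAlH(OtBu)3, which stops at the aldehyde and leaves the methyl enoate alone, so that C11 never passes through the alcohol level (no lactone with C12) and C9 is not exposed to base.

Step 23
Reactants: 36 bis-TBS aldehyde
Product: 37 target CNP0159496.2
Conditions: HF·pyridine, pyridine, THF, 0 °C to rt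
Reagents that add atoms: none
Why: Fluoride-mediated cleavage of both TBS ethers under buffered, weakly acidic conditions that should not epimerise the C9 aldehyde.

Compound list

1 | but-3-en-1-ol | C=CCCO | starting material
2 | 2-[(but-3-en-1-yloxy)methyl]naphthalene | C=CCCOCc1ccc2ccccc2c1 | intermediate
3 | but-3-en-2-one | CC(=O)C=C | starting material
4 | (3E)-6-(naphthalen-2-ylmethoxy)hex-3-en-2-one | CC(=O)/C=C/CCOCc1ccc2ccccc2c1 | intermediate
5 | diethyl propanedioate | CCOC(=O)CC(=O)OCC | starting material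
6 | diethyl 2-[(3R)-1-(naphthalen-2-ylmethoxy)-5-oxohexan-3-yl]propanedioate | CC(=O)C[C@@H](CCOCc1ccc2ccccc2c1)C(C(=O)OCC)C(=O)OCC | intermediate
7 | ethyl (1S,6R)-6-[2-(naphthalen-2-ylmethoxy)ethyl]-2,4-dioxocyclohexane-1-carboxylate (trans, drawn as the diketo tautomer) | CCOC(=O)[C@@H]1C(=O)CC(=O)C[C@H]1CCOCc2ccc3ccccc3c2 | intermediate
8 | ethyl (1S,6R)-4-ethoxy-6-[2-(naphthalen-2-ylmethoxy)ethyl]-2-oxocyclohex-3-ene-1-carboxylate | CCOC(=O)[C@@H]1C(=O)C=C(OCC)C[C@H]1CCOCc2ccc3ccccc3c2 | intermediate
9 | (5R)-3-ethoxy-5-[2-(naphthalen-2-ylmethoxy)ethyl]cyclohex-2-en-1-one | C1C(=O)C=C(OCC)C[C@H]1CCOCc2ccc3ccccc3c2 | intermediate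
10 | lithium (3R)-5-ethoxy-3-[2-(naphthalen-2-ylmethoxy)ethyl]cyclohexa-1,5-dien-1-olate (α′-enolate of 9) | C1=C(O[Li])C=C(OCC)C[C@H]1CCOCc2ccc3ccccc3c2 | intermediate
11 | (5R,6S)-3-ethoxy-6-methyl-5-[2-(naphthalen-2-ylmethoxy)ethyl]cyclohex-2-en-1-one (trans; the C6 epimer serves equally) | C[C@@H]1C(=O)C=C(OCC)C[C@H]1CCOCc2ccc3ccccc3c2 | intermediate
12 | 5-iodo-2-methylpent-2-ene | CC(C)=CCCI | starting material
13 | lithium (3R)-5-ethoxy-2-methyl-3-[2-(naphthalen-2-ylmethoxy)ethyl]cyclohexa-1,5-dien-1-olate (α′-enolate of 11) | CC1=C(O[Li])C=C(OCC)C[C@H]1CCOCc2ccc3ccccc3c2 | intermediate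
14 | (5R,6S)-3-ethoxy-6-methyl-6-(4-methylpent-3-en-1-yl)-5-[2-(naphthalen-2-ylmethoxy)ethyl]cyclohex-2-en-1-one | CC(C)=CCC[C@]1(C)C(=O)C=C(OCC)C[C@H]1CCOCc2ccc3ccccc3c2 | intermediate
15 | (4S,5R)-3-chloro-4-methyl-4-(4-methylpent-3-en-1-yl)-5-[2-(naphthalen-2-ylmethoxy)ethyl]cyclohex-2-en-1-one | CC(C)=CCC[C@]1(C)C(Cl)=CC(=O)C[C@H]1CCOCc2ccc3ccccc3c2 | intermediate
16 | lithium dienolate of 15 (O–Li on C1, C1=C10) | CC(C)=CCC[C@]1(C)C(Cl)=CC(O[Li])=C[C@H]1CCOCc2ccc3ccccc3c2 | intermediate
17 | (4S,5R,6R)-3-chloro-4,6-dimethyl-4-(4-methylpent-3-en-1-yl)-5-[2-(naphthalen-2-ylmethoxy)ethyl]cyclohex-2-en-1-one (the C6 epimer serves equally) | CC(C)=CCC[C@]1(C)C(Cl)=CC(=O)[C@H](C)[C@H]1CCOCc2ccc3ccccc3c2 | intermediate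
18 | tert-butyl bromoacetate | CC(C)(C)OC(=O)CBr | starting material
19 | lithium dienolate of 17 (O–Li on C1, C1=C10) | CC(C)=CCC[C@]1(C)C(Cl)=CC(O[Li])=C(C)[C@H]1CCOCc2ccc3ccccc3c2 | intermediate
20 | tert-butyl 2-[(1R,5S,6R)-4-chloro-1,5-dimethyl-5-(4-methylpent-3-en-1-yl)-6-[2-(naphthalen-2-ylmethoxy)ethyl]-2-oxocyclohex-3-en-1-yl]acetate | CC(C)=CCC[C@]1(C)C(Cl)=CC(=O)[C@](C)(CC(=O)OC(C)(C)C)[C@H]1CCOCc2ccc3ccccc3c2 | intermediate
21 | tert-butyl 2-[(1R,2S,5S,6R)-4-chloro-2-hydroxy-1,5-dimethyl-5-(4-methylpent-3-en-1-yl)-6-[2-(naphthalen-2-ylmethoxy)ethyl]cyclohex-3-en-1-yl]acetate (1α-OH) | CC(C)=CCC[C@]1(C)C(Cl)=C[C@H](O)[C@](C)(CC(=O)OC(C)(C)C)[C@H]1CCOCc2ccc3ccccc3c2 | intermediate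
22 | tert-butyl 2-[(1R,2S,4S,5S,6R)-4-chloro-2-hydroxy-1,5-dimethyl-5-(4-methylpent-3-en-1-yl)-6-[2-(naphthalen-2-ylmethoxy)ethyl]cyclohexyl]acetate (1α-OH, 3β-Cl) | CC(C)=CCC[C@]1(C)[C@@H](Cl)C[C@H](O)[C@](C)(CC(=O)OC(C)(C)C)[C@H]1CCOCc2ccc3ccccc3c2 | intermediate
23 | TBS ether of 22 (1α-OTBS, 3β-Cl, 5β-CH2CH2ONAP, 10α-CH2CO2tBu) | CC(C)=CCC[C@]1(C)[C@@H](Cl)C[C@H](O[Si](C)(C)C(C)(C)C)[C@](C)(CC(=O)OC(C)(C)C)[C@H]1CCOCc2ccc3ccccc3c2 | intermediate
24 | primary alcohol (23 with 5β-CH2CH2OH) | CC(C)=CCC[C@]1(C)[C@@H](Cl)C[C@H](O[Si](C)(C)C(C)(C)C)[C@](C)(CC(=O)OC(C)(C)C)[C@H]1CCO | intermediate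
25 | methyl (triphenylphosphoranylidene)acetate | COC(=O)C=P(c1ccccc1)(c1ccccc1)c1ccccc1 | starting material
26 | aldehyde (5β-CH2CHO) | CC(C)=CCC[C@]1(C)[C@@H](Cl)C[C@H](O[Si](C)(C)C(C)(C)C)[C@](C)(CC(=O)OC(C)(C)C)[C@H]1CC=O | intermediate
27 | coupling precursor: ring A diester with 1α-OTBS, 3β-Cl, 4β-Me, 4α-(4-methylpent-3-enyl), 10β-Me, 10α-CH2CO2tBu and 5β-(E)-CH2CH=CHCO2Me | CC(C)=CCC[C@]1(C)[C@@H](Cl)C[C@H](O[Si](C)(C)C(C)(C)C)[C@](C)(CC(=O)OC(C)(C)C)[C@H]1C/C=C/C(=O)OC | intermediate
28 | dilithium dianion of 27 (tert-butyl ester enolate at C9, 6Z-dienolate on the C5 arm) | CC(C)=CCC[C@]1(C)[C@@H](Cl)C[C@H](O[Si](C)(C)C(C)(C)C)[C@](C)(C=C(O[Li])OC(C)(C)C)[C@H]1/C=C\C=C(O[Li])OC | intermediate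
29 | trans-decalin 6-ene 8,9-diester (8α-CO2Me, 9β-CO2tBu, 1α-OTBS, 3β-Cl) | CC(C)=CCC[C@]1(C)[C@@H](Cl)C[C@H](O[Si](C)(C)C(C)(C)C)[C@]2(C)[C@@H](C(=O)OC(C)(C)C)[C@H](C(=O)OC)C=C[C@@H]12 | intermediate
30 | trans-decalin 7-ene-8-methyl ester with 9β-CO2tBu | CC(C)=CCC[C@]1(C)[C@@H](Cl)C[C@H](O[Si](C)(C)C(C)(C)C)[C@]2(C)[C@@H](C(=O)OC(C)(C)C)C(C(=O)OC)=CC[C@@H]12 | intermediate
31 | side-chain (R)-epoxide of 30 | CC1(C)O[C@@H]1CC[C@]2(C)[C@@H](Cl)C[C@H](O[Si](C)(C)C(C)(C)C)[C@]3(C)[C@@H](C(=O)OC(C)(C)C)C(C(=O)OC)=CC[C@@H]23 | intermediate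
32 | allylic TBS ether (side chain (R)-CH(OTBS)C(CH3)=CH2, 9β-CO2tBu) | C=C(C)[C@H](O[Si](C)(C)C(C)(C)C)CC[C@]1(C)[C@@H](Cl)C[C@H](O[Si](C)(C)C(C)(C)C)[C@]2(C)[C@@H](C(=O)OC(C)(C)C)C(C(=O)OC)=CC[C@@H]12 | intermediate
33 | trimethylsilyl ester at C11 | C=C(C)[C@H](O[Si](C)(C)C(C)(C)C)CC[C@]1(C)[C@@H](Cl)C[C@H](O[Si](C)(C)C(C)(C)C)[C@]2(C)[C@@H](C(=O)O[Si](C)(C)C)C(C(=O)OC)=CC[C@@H]12 | intermediate
34 | C11 carboxylic acid (9β-CO2H) | C=C(C)[C@H](O[Si](C)(C)C(C)(C)C)CC[C@]1(C)[C@@H](Cl)C[C@H](O[Si](C)(C)C(C)(C)C)[C@]2(C)[C@@H](C(=O)O)C(C(=O)OC)=CC[C@@H]12 | intermediate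
35 | C11 acid chloride | C=C(C)[C@H](O[Si](C)(C)C(C)(C)C)CC[C@]1(C)[C@@H](Cl)C[C@H](O[Si](C)(C)C(C)(C)C)[C@]2(C)[C@@H](C(=O)Cl)C(C(=O)OC)=CC[C@@H]12 | intermediate
36 | bis-TBS aldehyde (9β-CHO) | C=C(C)[C@H](O[Si](C)(C)C(C)(C)C)CC[C@]1(C)[C@@H](Cl)C[C@H](O[Si](C)(C)C(C)(C)C)[C@]2(C)[C@@H](C=O)C(C(=O)OC)=CC[C@@H]12 | intermediate
37 | CNP0159496.2: trans-decal-7-ene-8-carboxylic acid methyl ester with 1α-OH, 3β-Cl, 4β-Me, 4α-[(3R)-3-hydroxy-4-methylpent-4-enyl], 9β-CHO, 10β-Me | C=C(C)[C@H](O)CC[C@]1(C)[C@@H](Cl)C[C@H](O)[C@]2(C)[C@@H](C=O)C(C(=O)OC)=CC[C@@H]12 | target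

Total step count: 23. Longest linear sequence: 23 steps, from but-3-en-1-ol (1) to 37.

Steps most likely to fail

1. Step 17 (the proposed new method). A mono-enolate may close a five-membered ring by Michael addition to C7 before the dienolate has formed. Part of the dienolate may form with the E geometry, which cannot reach C9. The more acidic product may transfer a proton to unreacted enolate and then be over-oxidised. The anode may foul at −78 °C. Fallback: the electrode is given up and the coupling is run as a metal-templated reaction on the same dianion 28. After deprotonation of 27 as before, Fe(acac)3 (trivalent iron, 2.2 equiv, THF, −78 °C to rt) is added. This is the known oxidative heterocoupling of two different lithium enolates, which has also been used for ring closure. Both enolates are bound to the metal before electron transfer, so the bond forms inside the coordination sphere and not at a surface. The fallback sets out from 27, comes back at 29 and makes no new compound.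

2. Step 13. The C–Cl bond may be lost by hydrogenolysis, the side-chain alkene may be saturated at the pressure needed, or the allylic alcohol may isomerise to the ketone. Fallback: setting out from 21, the side-chain alkene is first masked by the Shi epoxidation of step 19, giving the epoxy allylic alcohol F1. The chloroalkene is then the only C=C bond and is hydrogenated under hydroxyl direction with the more active [Ir(cod)(PCy3)(py)]PF6 (H2 1 bar, CH2Cl2, 0 °C) to the epoxy chloro alcohol F2. Deoxygenation of the epoxide with PPh3 and catalytic CH3ReO3 (benzene, rt to 60 °C) restores the alkene and comes back to the route at 22.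

3. Step 12. Facial selectivity may be poor if the substrate's own bias opposes the catalyst, and the cis γ-hydroxy ester may lactonise. Fallback: setting out from 20, Luche reduction (NaBH4, CeCl3·7H2O, MeOH, −78 °C) is used if hydride adds mainly to the α-face, giving the 1β-epimer of the allylic alcohol F3. Mitsunobu inversion (4-nitrobenzoic acid, PPh3, diisopropyl azodicarboxylate, toluene, 0 °C to rt) gives the 1α 4-nitrobenzoate F4. Brief methanolysis (K2CO3, MeOH, 0 °C) comes back to the route at 21.

Further compounds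

F0 | step 17 | none | none
F1 | step 13 | epoxy allylic alcohol (21 with the side-chain alkene as its (R)-epoxide) | CC1(C)O[C@@H]1CC[C@]2(C)C(Cl)=C[C@H](O)[C@](C)(CC(=O)OC(C)(C)C)[C@H]2CCOCc3ccc4ccccc4c3
F2 | step 13 | epoxy chloro alcohol (22 with the side-chain alkene as its (R)-epoxide) | CC1(C)O[C@@H]1CC[C@]2(C)[C@@H](Cl)C[C@H](O)[C@](C)(CC(=O)OC(C)(C)C)[C@H]2CCOCc3ccc4ccccc4c3
F3 | step 12 | 1β-epimer of allylic alcohol 21 | CC(C)=CCC[C@]1(C)C(Cl)=C[C@@H](O)[C@](C)(CC(=O)OC(C)(C)C)[C@H]1CCOCc2ccc3ccccc3c2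
F4 | step 12 | 1α 4-nitrobenzoate of allylic alcohol 21 | CC(C)=CCC[C@]1(C)C(Cl)=C[C@H](OC(=O)c2ccc(cc2)[N+](=O)[O-])[C@](C)(CC(=O)OC(C)(C)C)[C@H]1CCOCc2ccc3ccccc3c2
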